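(The numbers are made up.)

Late in a run, what I watched was how the Z still unmatched shared itself between D and its own kind.

    G → Z (k1 = 9.9 × 10⁻⁴ /min, Ea1 = 119 kJ/mol)
    X → D (k2 = 8.9 × 10⁻⁴ /min, Ea2 = 105 kJ/mol)
    Z + D → Z.D (k3 = 0.11 /M/min, Ea3 = 55.0 kJ/mol)
    2 Z → Z2 (k4 = 0.012 /M/min, Ea4 = 75.0 kJ/mol)
    X + J → X.J (k5 = 0.13 /M/min, Ea5 = 81.0 kJ/mol)
    (constants at 70 °C)

| flask | G | X | J | temperature | time |
|---|---|---|---|---|---|
| dawn | 0.10 M | 1.30 equiv | 5.00 mM | 70 °C | 12 d |
| midnight | 0.10 M | 1.30 equiv | 5.00 mM | 40 °C | 12 d |
| winter | 0.10 M | 1.30 equiv | 5.00 mM | 130 °C | 12 d |
| dusk | 0.10 M | 1.30 equiv | 5.00 mM | 100 °C | 12 d |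

* the flask with the highest amount of Z.D, in percent of the G charged ("all alike" if they lie within 1.5 percentage points) (dawn / midnight / winter / dusk / all alike)
* final Z.D, as a percentage of the G charged, in dawn
* final Z.D, as a percentage of the G charged, in midnight
* final Z.D, as a percentage of the G charged, in winter
* final Z.D, as a percentage of the G charged, in dusk

- a species is counted by the G in it: one Z2 counts as two
- a step written with two of one species runs at k times the square of its concentration and takes two of it each time
- at 70 °C the constants are as listed, elsewhere as the activation energies make them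

I began with the terms of that sharing. When Z and D stand equal, Z goes to Z2 at twice 0.012 /M/min times its concentration squared and to D at 0.11 /M/min times the same square. The ratio of these two losses, which I called s, a selectivity factor, was therefore 0.218 in dawn. Equal concentrations are the zero of this scale, and any other ratio of Z to D multiplies s. Step 4 has the higher barrier by 20.0 kJ/mol, so s came to 0.111 in midnight, 0.383 in dusk and 0.619 in winter.

Next came J. With X at its charge in dawn, the pseudo-first-order constant of J was 0.0169 /min, far faster than the 8.9 × 10⁻⁴ /min at which X turns into D. So I took the charge of J off X, which left e = 1.25 equivalents of D.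

Then I supposed both species were made before coupling began. Each D lost then costs Z one plus s times Z/D, and integrating until Z is gone gives Z.D per G charged as Y = e[1 − (1 − (1 − s)/e)^(1/(1 − s))]. This gave 89.4% in dawn, 83.5% in dusk and 76.9% in winter. In midnight, step 1 slows to 1.82 × 10⁻⁵ /min, so 12 d converts 27.0% of G. Y of 94.1% then shrinks to 25.4%.

The weak link was that supposition. I reforged it with φ, the rate of making D from the e equivalents over the rate of making Z at the start, where one is the symmetric zero. It stood at 1.12 in dawn, 0.757 in dusk and 0.541 in winter. With φ below one in dusk and winter, Z began faster than D, so I expected Y to read high there, and low in dawn, where φ stood above one. I could give the direction, not the size.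

The forecast named dawn, with 90% in dawn, 22% in midnight, 71% in winter and 83% in dusk, holding that “Heating then favours the higher-barrier dimerisation over capture by D”. Its winter figure lay lower than my Y, and its midnight figure lower than my reckoning.

The run gave 91.6% in dawn, 22.5% in midnight, 71.1% in winter and 80.1% in dusk, so dawn stood highest. At the end of dawn, Z2 held 8.37% of the G charged. Y built on s fell short of the run by 2.2 percentage points in dawn, where φ lay above one. It overshot by 3.4 points in dusk and 5.8 points in winter, where φ lay below one.

In the flask like midnight kept at 55 °C, s was 0.158, so Y was 91.9%. Conversion of 92.1% brought that to 84.6%, and with φ at 1.41, above one, I looked for the run to lie higher. The run gave 87.5%.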